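**Retrosynthetic overview**

- Numbering: chain C1 (lactone carbonyl) to C13. Ring C is the butenolide (C1–C4), ring B the 2,4-disubstituted furan on C13, ring A the 3-furyl ring.
- The plan rests on the E-trisubstituted C10=C11 bond of the C8–C11 E,E-diene, whose C10 methyl is cis to C12. C10–CH3 and C11–C12 are cut together, back to E-enyne 9, trimethylaluminium 10 and oxirane 11.
- C13–ring B is cut to a homoallylic zinc reagent and bromide 19. Rings A and B are joined through a carbinol that is then deoxygenated.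
- Exocyclic C4=C5 is cut to aldehyde 24 and silyloxyfuran 26, and is made by an erythro-selective vinylogous aldol followed by anti-elimination. C6 comes from the (R)-hydroxy ester 1.
- No ring is built: rings A and B are bought furans and ring C is 3-methylfuran-2(5H)-one. Order of assembly: A–B, then chain–B, then ring C.

Key step: step 8

Remark: in the target SMILES C6 is cis to ring carbon C3 and trans to the ring oxygen across C4=C5, so the ylidene butenolide is E and the endgame is built for that isomer.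
Remark: aldol adducts are drawn as the Felkin epimer at C5; C4 and C5 are erased in step 17 and only their relative (4,5-erythro) configuration matters.

**Route**

Step 1
Reactants: 1 methyl (R)-3-hydroxy-2-methylpropanoate
Product: 2 methyl (2R)-3-[(tert-butyldimethylsilyl)oxy]-2-methylpropanoate
Conditions: TBSCl, imidazole, CH2Cl2, 0 °C→rt
Reagents that add atoms: tert-butyldimethylsilyl chloride, CC(C)(C)[Si](C)(C)Cl
Why: Imidazole-promoted silyl ether formation masks the future C5 oxygen without touching the C6 stereocentre.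

Step 2
Reactants: 2 methyl (2R)-3-[(tert-butyldimethylsilyl)oxy]-2-methylpropanoate
Product: 3 (2S)-3-[(tert-butyldimethylsilyl)oxy]-2-methylpropan-1-ol
Conditions: DIBAL-H (iBu2AlH), CH2Cl2, −78→0 °C; aq. potassium sodium tartrate
Reagents that add atoms: none
Why: Hydride reduction of the ester to the primary alcohol under non-basic conditions should neither epimerise the α-centre nor move the silyl group.

Step 3
Reactants: 3 (2S)-3-[(tert-butyldimethylsilyl)oxy]-2-methylpropan-1-ol
Product: 4 tert-butyl{[(2R)-3-iodo-2-methylpropyl]oxy}dimethylsilane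
Conditions: PPh3, I2, imidazole, CH2Cl2, 0 °C
Reagents that add atoms: iodine, II
Why: Appel-type iodination displaces the primary oxyphosphonium by iodide (SN2) and leaves the β-stereocentre alone.

Step 4
Reactants: 4 tert-butyl{[(2R)-3-iodo-2-methylpropyl]oxy}dimethylsilane
Product: 5 tert-butyldimethyl{[(2S)-2-methylpent-4-yn-1-yl]oxy}silane
Conditions: HC≡CLi·H2NCH2CH2NH2, DMSO, 0 °C→rt
Reagents that add atoms: lithium acetylide–ethylenediamine complex, [Li]C#C.NCCN
Why: SN2 alkylation of the acetylide by the primary iodide in DMSO forms C7–C8 and installs the terminal alkyne.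

Step 5
Reactants: 5 tert-butyldimethyl{[(2S)-2-methylpent-4-yn-1-yl]oxy}silane
Product: 7 tert-butyl{[(2S,4E)-5-iodo-2-methylpent-4-en-1-yl]oxy}dimethylsilane, via alkenylzirconocene chloride 6 (not isolated)
Conditions: Cp2Zr(H)Cl, THF, rt, dark; then I2, 0 °C
Reagents that add atoms: iodine, II
Why: Hydrozirconation adds H–Zr syn with zirconium on the terminal carbon, and iodinolysis with retention fixes the E geometry of C8=C9.

Step 6
Reactants: 7 tert-butyl{[(2S,4E)-5-iodo-2-methylpent-4-en-1-yl]oxy}dimethylsilane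
Product: 8 tert-butyldimethyl{[(2S,4E)-2-methyl-7-(trimethylsilyl)hept-4-en-6-yn-1-yl]oxy}silane
Conditions: HC≡CSiMe3, Pd(PPh3)2Cl2 (cat.), CuI (cat.), Et3N, THF, rt
Reagents that add atoms: ethynyltrimethylsilane, C#C[Si](C)(C)C
Why: Sonogashira coupling of the alkenyl iodide forms C9–C10 with retention of the E alkene.

Step 7
Reactants: 8 tert-butyldimethyl{[(2S,4E)-2-methyl-7-(trimethylsilyl)hept-4-en-6-yn-1-yl]oxy}silane
Product: 9 tert-butyldimethyl{[(2S,4E)-2-methylhept-4-en-6-yn-1-yl]oxy}silane
Conditions: K2CO3 (cat.), MeOH, rt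
Reagents that add atoms: none
Why: Base-catalysed methanolysis cleaves the alkynyl C–Si bond selectively, the alkyl silyl ether being stable to carbonate.

Step 8
Reactants: 9 tert-butyldimethyl{[(2S,4E)-2-methylhept-4-en-6-yn-1-yl]oxy}silane, 10 trimethylaluminium, 11 oxirane
Product: 14 (3E,5E,8S)-9-[(tert-butyldimethylsilyl)oxy]-4,8-dimethylnona-3,5-dien-1-ol, via dienyl(dimethyl)alane 12 (not isolated), via lithium butyl(dienyl)dimethylalanate 13 (not isolated)
Conditions: Cp2ZrCl2 (cat.), (CH2Cl)2, rt; volatiles removed in vacuo; hexane, n-BuLi, 0 °C; THF, oxirane, 0 °C→rt; aq. potassium sodium tartrate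
Reagents that add atoms: none
Why: The methylzirconocene–aluminium species formed from Me3Al and Cp2ZrCl2 adds methyl and metal across the terminal alkyne through a four-centre syn carbometalation, methyl to the internal carbon C10 and metal to C11, and transmetalation gives the (E)-dienylalane 12. n-BuLi turns 12 into alanate 13, whose alkenyl ligand opens oxirane by SN2 attack with retention at C11, so the C10 methyl ends cis to C12. The closest known reaction type is the zirconium-catalysed carboalumination of terminal alkynes with epoxide capture of the derived alkenylalanate. No ring is closed and no stereocentre is formed; the C10=C11 geometry follows from syn addition plus retention, and C6 is remote and untouched. The step needs methyl delivery to C10, reaction at the alkyne and not at the C8=C9 alkene, and transfer of the alkenyl and not the methyl or butyl ligand; the terminal alkyne directs the metal to the unsubstituted carbon, the 1,2-disubstituted alkene is inert to carboalumination, and the sp2 ligand of the alanate migrates preferentially. Stripping excess Me3Al before n-BuLi is added keeps the epoxide from being consumed by methyl transfer.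

Step 9
Reactants: 15 3-bromofuran, 16 4-bromofuran-2-carbaldehyde
Product: 18 (4-bromofuran-2-yl)(furan-3-yl)methanol (racemic), via 3-furyllithium 17 (not isolated)
Conditions: 15, n-BuLi, Et2O, −78 °C; then 16, −78 °C; H2O
Reagents that add atoms: none
Why: Bromine–lithium exchange at −78 °C gives 3-furyllithium, which should add to the aldehyde faster than it isomerises to the 2-lithio isomer or exchanges with the ring B bromide; the carbinol centre is removed in step 10.

Step 10
Reactants: 18 (4-bromofuran-2-yl)(furan-3-yl)methanol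
Product: 19 4-bromo-2-(furan-3-ylmethyl)furan
Conditions: Et3SiH (excess), CF3CO2H, CH2Cl2, −20→0 °C
Reagents that add atoms: none
Why: Ionic hydrogenation, in which the doubly furyl-stabilised cation forms at low temperature and is trapped by silane hydride; excess silane limits Friedel–Crafts oligomerisation.

Step 11
Reactants: 14 (3E,5E,8S)-9-[(tert-butyldimethylsilyl)oxy]-4,8-dimethylnona-3,5-dien-1-ol
Product: 20 tert-butyl{[(2S,4E,6E)-9-iodo-2,6-dimethylnona-4,6-dien-1-yl]oxy}dimethylsilane
Conditions: PPh3, I2, imidazole, CH2Cl2, 0 °C, dark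
Reagents that add atoms: iodine, II
Why: Appel-type iodination of the primary homoallylic alcohol under imidazole buffering leaves the diene and the silyl ether intact.

Step 12
Reactants: 20 tert-butyl{[(2S,4E,6E)-9-iodo-2,6-dimethylnona-4,6-dien-1-yl]oxy}dimethylsilane, 19 4-bromo-2-(furan-3-ylmethyl)furan
Product: 22 tert-butyl{[(2S,4E,6E)-9-[5-(furan-3-ylmethyl)furan-3-yl]-2,6-dimethylnona-4,6-dien-1-yl]oxy}dimethylsilane, via alkylzinc iodide 21 (not isolated)
Conditions: Zn dust (activated), LiCl, THF, 40 °C; then 19, Pd(OAc)2 (cat.), SPhos (cat.), THF, rt→45 °C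
Reagents that add atoms: none
Why: LiCl-assisted zinc insertion gives the primary alkylzinc iodide, and Negishi coupling with the β-bromofuran under a bulky biarylphosphine, which favours reductive elimination from palladium over β-hydride elimination, forms the C13–ring B bond.

Step 13
Reactants: 22 tert-butyl{[(2S,4E,6E)-9-[5-(furan-3-ylmethyl)furan-3-yl]-2,6-dimethylnona-4,6-dien-1-yl]oxy}dimethylsilane
Product: 23 (2S,4E,6E)-9-[5-(furan-3-ylmethyl)furan-3-yl]-2,6-dimethylnona-4,6-dien-1-ol
Conditions: Bu4NF, THF, 0 °C→rt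
Reagents that add atoms: none
Why: Fluoride cleavage of the silyl ether frees the C5 alcohol under conditions harmless to the furans and the diene.

Step 14
Reactants: 23 (2S,4E,6E)-9-[5-(furan-3-ylmethyl)furan-3-yl]-2,6-dimethylnona-4,6-dien-1-ol
Product: 24 (2S,4E,6E)-9-[5-(furan-3-ylmethyl)furan-3-yl]-2,6-dimethylnona-4,6-dienal
Conditions: Dess–Martin periodinane, NaHCO3, CH2Cl2, 0 °C→rt; used crude at once
Reagents that add atoms: none
Why: Buffered Dess–Martin oxidation gives the aldehyde under non-enolising conditions, so the C6 configuration should be retained.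

Step 15
Reactants: 25 3-methylfuran-2(5H)-one
Product: 26 3-methyl-2-(trimethylsilyloxy)furan
Conditions: Me3SiOTf, Et3N, Et2O, 0 °C; distilled, used fresh
Reagents that add atoms: trimethylsilyl trifluoromethanesulfonate, C[Si](C)(C)OS(=O)(=O)C(F)(F)F
Why: Soft enolisation, with amine γ-deprotonation and O-silylation of the butenolide, gives the aromatic 2-silyloxyfuran.

Step 16
Reactants: 24 (2S,4E,6E)-9-[5-(furan-3-ylmethyl)furan-3-yl]-2,6-dimethylnona-4,6-dienal, 26 3-methyl-2-(trimethylsilyloxy)furan
Product: 28 (5S)-5-{(1R,2S,4E,6E)-9-[5-(furan-3-ylmethyl)furan-3-yl]-1-hydroxy-2,6-dimethylnona-4,6-dien-1-yl}-3-methylfuran-2(5H)-one, via O-trimethylsilyl aldol ether 27 (not isolated)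
Conditions: Bu4NF (cat.), THF, −78 °C; then aq. citric acid, rt
Reagents that add atoms: none
Why: Fluoride-triggered vinylogous Mukaiyama aldol addition, in which the furanolate released from 26 attacks the aldehyde through its γ-carbon in an open transition state that favours the 4,5-erythro (unlike) adduct, the reverse of the threo preference under Lewis acid promotion, while silyl transfer to the aldolate carries the chain and Felkin–Anh control from C6 should set C5 as drawn.

Step 17
Reactants: 28 (5S)-5-{(1R,2S,4E,6E)-9-[5-(furan-3-ylmethyl)furan-3-yl]-1-hydroxy-2,6-dimethylnona-4,6-dien-1-yl}-3-methylfuran-2(5H)-one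
Product: 29 (5E)-5-{(2S,4E,6E)-9-[5-(furan-3-ylmethyl)furan-3-yl]-2,6-dimethylnona-4,6-dien-1-ylidene}-3-methylfuran-2(5H)-one
Conditions: PPh3, DIAD, THF, −20 °C→rt, dark
Reagents that add atoms: none
Why: Mitsunobu-type dehydration, in which the C5 alkoxyphosphonium ion loses the acidic C4–H by antiperiplanar E2 elimination; from the 4,5-erythro adduct this places C6 cis to C3 and trans to the ring oxygen, giving the E exocyclic alkene without touching C6.

**Compound list**

1 | methyl (R)-3-hydroxy-2-methylpropanoate | COC(=O)[C@H](C)CO | starting material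
2 | methyl (2R)-3-[(tert-butyldimethylsilyl)oxy]-2-methylpropanoate | COC(=O)[C@H](C)CO[Si](C)(C)C(C)(C)C | intermediate
3 | (2S)-3-[(tert-butyldimethylsilyl)oxy]-2-methylpropan-1-ol | OC[C@H](C)CO[Si](C)(C)C(C)(C)C | intermediate
4 | tert-butyl{[(2R)-3-iodo-2-methylpropyl]oxy}dimethylsilane | IC[C@H](C)CO[Si](C)(C)C(C)(C)C | intermediate
5 | tert-butyldimethyl{[(2S)-2-methylpent-4-yn-1-yl]oxy}silane | C#CC[C@H](C)CO[Si](C)(C)C(C)(C)C | intermediate
6 | chlorobis(cyclopentadienyl)[(1E,4S)-5-(tert-butyldimethylsilyloxy)-4-methylpent-1-en-1-yl]zirconium | Cl[Zr](/C=C/C[C@H](C)CO[Si](C)(C)C(C)(C)C)(C1C=CC=C1)C1C=CC=C1 | intermediate (not isolated)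
7 | tert-butyl{[(2S,4E)-5-iodo-2-methylpent-4-en-1-yl]oxy}dimethylsilane | I/C=C/C[C@H](C)CO[Si](C)(C)C(C)(C)C | intermediate
8 | tert-butyldimethyl{[(2S,4E)-2-methyl-7-(trimethylsilyl)hept-4-en-6-yn-1-yl]oxy}silane | C[Si](C)(C)C#C/C=C/C[C@H](C)CO[Si](C)(C)C(C)(C)C | intermediate
9 | tert-butyldimethyl{[(2S,4E)-2-methylhept-4-en-6-yn-1-yl]oxy}silane | C#C/C=C/C[C@H](C)CO[Si](C)(C)C(C)(C)C | intermediate
10 | trimethylaluminium | C[Al](C)C | starting material
11 | oxirane | C1CO1 | starting material
12 | [(1E,3E,6S)-7-(tert-butyldimethylsilyloxy)-2,6-dimethylhepta-1,3-dien-1-yl]dimethylalane | C[Al](C)/C=C(C)/C=C/C[C@H](C)CO[Si](C)(C)C(C)(C)C | intermediate (not isolated)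
13 | lithium butyl[(1E,3E,6S)-7-(tert-butyldimethylsilyloxy)-2,6-dimethylhepta-1,3-dien-1-yl]dimethylalanate | [Li+].CCCC[Al-](C)(C)/C=C(C)/C=C/C[C@H](C)CO[Si](C)(C)C(C)(C)C | intermediate (not isolated)
14 | (3E,5E,8S)-9-[(tert-butyldimethylsilyl)oxy]-4,8-dimethylnona-3,5-dien-1-ol | OCC/C=C(C)/C=C/C[C@H](C)CO[Si](C)(C)C(C)(C)C | intermediate
15 | 3-bromofuran | Brc1ccoc1 | starting material
16 | 4-bromofuran-2-carbaldehyde | O=Cc1cc(Br)co1 | starting material
17 | 3-furyllithium | [Li]c1ccoc1 | intermediate (not isolated)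
18 | (4-bromofuran-2-yl)(furan-3-yl)methanol (racemic) | OC(c1cc(Br)co1)c1ccoc1 | intermediate
19 | 4-bromo-2-(furan-3-ylmethyl)furan | Brc1coc(Cc2ccoc2)c1 | intermediate
20 | tert-butyl{[(2S,4E,6E)-9-iodo-2,6-dimethylnona-4,6-dien-1-yl]oxy}dimethylsilane | ICC/C=C(C)/C=C/C[C@H](C)CO[Si](C)(C)C(C)(C)C | intermediate
21 | [(3E,5E,8S)-9-(tert-butyldimethylsilyloxy)-4,8-dimethylnona-3,5-dien-1-yl](iodo)zinc | I[Zn]CC/C=C(C)/C=C/C[C@H](C)CO[Si](C)(C)C(C)(C)C | intermediate (not isolated)
22 | tert-butyl{[(2S,4E,6E)-9-[5-(furan-3-ylmethyl)furan-3-yl]-2,6-dimethylnona-4,6-dien-1-yl]oxy}dimethylsilane | CC(C)(C)[Si](C)(C)OC[C@@H](C)C/C=C/C(C)=C/CCc1coc(Cc2ccoc2)c1 | intermediate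
23 | (2S,4E,6E)-9-[5-(furan-3-ylmethyl)furan-3-yl]-2,6-dimethylnona-4,6-dien-1-ol | OC[C@@H](C)C/C=C/C(C)=C/CCc1coc(Cc2ccoc2)c1 | intermediate
24 | (2S,4E,6E)-9-[5-(furan-3-ylmethyl)furan-3-yl]-2,6-dimethylnona-4,6-dienal | O=C[C@@H](C)C/C=C/C(C)=C/CCc1coc(Cc2ccoc2)c1 | intermediate
25 | 3-methylfuran-2(5H)-one | CC1=CCOC1=O | starting material
26 | 3-methyl-2-(trimethylsilyloxy)furan | Cc1ccoc1O[Si](C)(C)C | intermediate
27 | (5S)-5-{(1R,2S,4E,6E)-9-[5-(furan-3-ylmethyl)furan-3-yl]-2,6-dimethyl-1-(trimethylsilyloxy)nona-4,6-dien-1-yl}-3-methylfuran-2(5H)-one | CC1=C[C@@H]([C@H](O[Si](C)(C)C)[C@@H](C)C/C=C/C(C)=C/CCc2coc(Cc3ccoc3)c2)OC1=O | intermediate (not isolated)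
28 | (5S)-5-{(1R,2S,4E,6E)-9-[5-(furan-3-ylmethyl)furan-3-yl]-1-hydroxy-2,6-dimethylnona-4,6-dien-1-yl}-3-methylfuran-2(5H)-one | CC1=C[C@@H]([C@H](O)[C@@H](C)C/C=C/C(C)=C/CCc2coc(Cc3ccoc3)c2)OC1=O | intermediate
29 | (5E)-5-{(2S,4E,6E)-9-[5-(furan-3-ylmethyl)furan-3-yl]-2,6-dimethylnona-4,6-dien-1-ylidene}-3-methylfuran-2(5H)-one | CC1=C/C(=C\[C@@H](C)C/C=C/C(C)=C/CCc2coc(Cc3ccoc3)c2)OC1=O | target

**Summary**

Total step count: 17. Longest linear sequence: 14 steps (steps 1–8, 11–14, 16, 17).

Steps most likely to fail: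

1. Step 16. The fluoride-triggered addition may show poor simple diastereoselection toward the 4,5-erythro series, and the free furanolate may epimerise the aldehyde at C6. Fallback: from aldehyde 24, silyloxyfuran 26 is added under BF3·OEt2 (CH2Cl2, −78 °C), which should favour the 4,5-threo adduct (5R)-5-{(1R,2S,4E,6E)-9-[5-(furan-3-ylmethyl)furan-3-yl]-1-hydroxy-2,6-dimethylnona-4,6-dien-1-yl}-3-methylfuran-2(5H)-one F1 without exposing the aldehyde to base. The acidic C4–H is then equilibrated with Et3N and catalytic DMAP in CH2Cl2 at rt toward the 4,5-erythro epimer, recovered F1 is recycled, and the route is rejoined at 28.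

2. Step 17. Stereospecificity may be lost if C4 is deprotonated before the C5–O bond breaks (E1cB), or if the oxyphosphonium salt epimerises at C4; either leak gives the Z ylidene. Fallback: from aldehyde 24 the threo adduct F1 is made as described for step 16 and dehydrated by a syn pathway. The Burgess reagent (benzene, rt→50 °C) converts it into the triethylammonium N-(methoxycarbonyl)sulfamate ester of the threo adduct F2, whose cyclic syn-elimination removes the C4–H cis to the C5–O bond and places C6 cis to C3. The route is rejoined at 29.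

3. Step 12. The homoallyl palladium intermediate may undergo β-hydride elimination to a conjugated triene, or zinc insertion and oxidative addition to the electron-rich β-bromofuran may be sluggish. Fallback: from iodide 20, iodine–lithium exchange (t-BuLi, Et2O, −78 °C) gives (3E,5E,8S)-9-[(tert-butyldimethylsilyl)oxy]-4,8-dimethylnona-3,5-dien-1-yllithium F3. Capture with B-methoxy-9-borabicyclo[3.3.1]nonane gives lithium B-alkyl-B-methoxy-9-borabicyclo[3.3.1]nonan-9-uide F4, and B-alkyl Suzuki–Miyaura coupling with bromide 19 (Pd(dppf)Cl2, aq. K3PO4, DMF, rt) rejoins the route at 22.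

**Further compounds**

F1 | step 16 | (5R)-5-{(1R,2S,4E,6E)-9-[5-(furan-3-ylmethyl)furan-3-yl]-1-hydroxy-2,6-dimethylnona-4,6-dien-1-yl}-3-methylfuran-2(5H)-one | CC1=C[C@H]([C@H](O)[C@@H](C)C/C=C/C(C)=C/CCc2coc(Cc3ccoc3)c2)OC1=O
F2 | step 17 | triethylammonium N-(methoxycarbonyl)sulfamate ester of F1 at the C5 oxygen | CC1=C[C@H]([C@H](OS(=O)(=O)[N-]C(=O)OC)[C@@H](C)C/C=C/C(C)=C/CCc2coc(Cc3ccoc3)c2)OC1=O.CC[NH+](CC)CC
F3 | step 12 | (3E,5E,8S)-9-[(tert-butyldimethylsilyl)oxy]-4,8-dimethylnona-3,5-dien-1-yllithium | [Li]CC/C=C(C)/C=C/C[C@H](C)CO[Si](C)(C)C(C)(C)C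
F4 | step 12 | lithium 9-[(3E,5E,8S)-9-(tert-butyldimethylsilyloxy)-4,8-dimethylnona-3,5-dien-1-yl]-9-methoxy-9-borabicyclo[3.3.1]nonan-9-uide | [Li+].CO[B-]1(CC/C=C(C)/C=C/C[C@H](C)CO[Si](C)(C)C(C)(C)C)C2CCCC1CCC2
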